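The data come from a simulation for substances that don't exist; the scatter is artificial.

Count the D left in the flask, not the Q made. In this closed, stirred flask X turns D into Q, and the flask has been followed for a while.

| setting | maple | flask |
|---|---|---|
| D | 0.10 M | 0.10 M |
| X | 91 µM | 91 µM |
| remark | the very flask that is asked about, followed so far |  |
| time |  | 8.0 d |

maple run (percent of the D charged)

| time / d | Q / % | D / % |
|---|---|---|
| 0.250 | 43.1 | 56.7 |
| 0.417 | 61.8 | 37.4 |
| 0.625 | 77.0 | 23.3 |
| 0.833 | 83.9 | 15.9 |
| 1.25 | 88.8 | 11.7 |
| 2.00 | 90.0 | 10.5 |
| 3.00 | 89.1 | 11.2 |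

(scatter of a reading: 0.3 percentage points)



1. Q at 8.0 d, in percent of the D charged
2. amount of Q if the flask were left three thousand times as long, in percent of the D charged

I kept books on D, the limiting reagent. The first two entries were D and Q. They summed to 99.8% at 0.250 d and 100.3% at 3.00 d. A third entry, one D on each X, came to 0.0910% of the charge, and the readings scatter by 0.3 percentage points. So two entries closed the books within the scatter.

Next I took the fraction left, D over D plus Q on the plateau, from the readings at 2.00 d and 3.00 d. As a reading, it came to 10.8%. In the readings, the excess of D over that level fell at 3.97 d⁻¹ between 0.417 d and 0.833 d, so 8.0 d held about 31.8 time constants. I therefore committed to 89.2% of Q, at 8.0 d and for the long flask alike.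

The forecast gave 89.5% (88.3% to 90.6%) at 8.0 d and 89.5% (82% to 97%) for the long flask. My figure lay 0.31 points below it. Its ground was this: “The readings suggest a reversible D ⇌ Q equilibrium.”

The flask gave 89.3% of Q at 8.0 d and 89.3% for the long flask, inside both ranges of the forecast.

    D + X ⇌ G (K = 22.0 M⁻¹, k = 5660 M⁻¹ h⁻¹)
    G ⇌ X + Q (K = 0.380 M, k = 165 h⁻¹)

The D of the flask stood at 10.7% at 8.00 d, against the fraction left of 10.8% as read. That D remained because of the way back from G, the form of the catalyst holding D, to D and X. The run without that way back converted 100% of D, against 89.3%. In the neighbour charged with 5.5 × 10⁻⁵ M of X, the same fraction left gave 89.2% of Q, and that flask reached 89.3%, with 11% of its D left.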